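## Structural features

Compound 18 is a naphthazarin: ring A (the quinone, C1–C4 with C4a and C8a) is fused to ring B (the dihydroxybenzene, C5–C8), and the two tautomers exchange the roles of the rings by double proton transfer. C2 of ring A is bonded to C1' of a cyclobutane (ring C). In ring C, C1' is a tertiary carbinol carbon esterified with (2Z)-2-methylbut-2-enoic acid, C2' carries a gem-dimethyl group, and C3' and C4' are methylenes. C1' (R) is the only stereocentre; it is fully substituted and adjoins the quaternary C2', so there is no neighbouring stereocentre to relay from. The fragile features are: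
- the Z-alkene of the ester, which drifts to the E-isomer under base, nucleophilic catalysts, acid or heat;
- the tertiary ester, which ionises or eliminates once the adjacent ring is electron-rich or reduced;
- the base- and reductant-sensitive naphthazarin;
- the strained ring C, which opens when C1' becomes cationic or when a free C1'–OH faces an acceptor group on C4'.

The real difficulty is the enantioselective construction of the congested C1'–C2' pair inside ring C, and then the acylation of the shielded C1' oxygen without isomerising the acyl group. The key step exploits the fact that C1' and C2' are the carbonyl and α-carbons of an aryl isopropyl ketone, hence the two carbons of its silyl enol ether. The unfunctionalised C3'–C4' edge can then come from an acrylate whose carboxyl group on C4' is removed afterwards.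

## Logic of the disconnections

**18 ⇒ 14 + 15.** The bonds C4a–C5 and C8a–C8 of ring B are cut. A cycloaddition, ring opening and tautomerisation sequence delivers both peri-hydroxyls unprotected and at the final oxidation level, so no aryl ether has to be cleaved next to the tertiary ester. The bicyclic core is reduced to a monocyclic ring. The forward step must add the diene only to the unsubstituted C=C of 14, and the collapse of 16 through 17 must run without base.

**14 ⇒ 13.** No skeletal bond is cut; the two ring carbonyls are traced back to two aryl O–CH3 groups. The dimethoxyarene is the form of ring A that survives Lewis acid, alkoxide, radical and fluoride chemistry. The forward oxidation must spare the Z-alkene and must not fragment ring C. For that reason the acyl group is already in place: a free 1-arylcyclobutanol would be opened by a one-electron oxidant.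

**13 ⇒ 10 + 11 (through 12).** The acyl C–O bond is cut. The geometrically labile ester is introduced as late as base chemistry allows; no base is used after it. This removes the only configurationally labile alkene from all earlier steps. The forward step must acylate an oxygen flanked by a quaternary carbon and an ortho-substituted arene without Z-to-E isomerisation, which calls for a preformed alkoxide, a symmetrical anhydride and no nucleophilic catalyst.

**10 ⇒ 9.** The O–Si bond is restored. The silyl group is what makes the C1' oxygen a donor in the ring-forming step. The forward cleavage must use fluoride and not acid, because a cation at C1' would open or rearrange ring C.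

**9 ⇒ 7 ⇒ 6 (through 8).** A C4'–carboxyl bond is added back. C3' and C4' carry no function in 18, so an activating group has to be placed there to turn them into an electron-poor alkene. A carboxyl group is chosen because a radical chain removes it without touching C1'. Decarboxylation must precede desilylation, since a free β-hydroxy ester on a cyclobutane would open by retro-aldol cleavage. The secondary cyclobutyl radical must be reduced faster than it can fragment.

**6 ⇒ 4 + 5.** The bonds C2'–C3' and C1'–C4' are cut. This is the only division of ring C into two π-components of complementary polarity that leaves the two fully substituted carbons C1' and C2' already joined. Ring C, the quaternary C2' and the C1' stereocentre then come from two achiral, acyclic pieces in one step. The forward step demands catalyst control over the ring-closure face, closure faster than silyl transfer, and a Lewis acid that tolerates the methoxy groups.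

**4 ⇒ 3 ⇒ 1 + 2.** The O–Si bond and then the aryl–C(O) bond are cut. Enolisation of 3 can only occur towards the isopropyl methine, and the β-carbon of 4 bears two identical methyl groups, so there is no regiochemical or geometrical question. All four free positions of 1 are equivalent, so the acylation has one possible outcome.

## Other disconnections considered

Alternative 1: The cut runs through C4–C4a and C1–C8a, so that ring B enters as an aryne and ring A as a furan that already carries ring C and the ester. In the forward sense CsF would release the aryne from the silyl aryl triflate A1 in the presence of the 3-furyl cyclobutyl ester A2. A [4+2] addition across the furan 2,5-positions would then close the new carbocycle as the oxygen-bridged dihydronaphthalene A3, as two bridgehead epimers that converge later.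
- In its favour: aryne–furan cycloaddition is dependable, runs near room temperature under fluoride, leaves the ester alone and is fully convergent, and a symmetrical aryne poses no regiochemical question. In the mildness of the key step and in convergence this plan is the better one.
- Against it here: the key step creates no stereocentre. C1' would have to be set earlier, by an enantioselective addition of a 3-furylmetal reagent to the hindered ketone A4 or by resolution, and the shielded tertiary alcohol would still have to be acylated. A3 is not at the quinone oxidation level; it needs acid-induced opening of the oxygen bridge, which places positive charge next to the tertiary allylic ester, and then an oxidation. The two ring B methyl ethers, peri to the quinone carbonyls, would then have to be cleaved with strong Lewis acids or by an oxidation–reduction detour that the tertiary ester is unlikely to survive.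
- Comparison: structurally, both key steps form one ring and two bonds. Mechanistically, the aryne addition is the more predictable event, whereas the chosen [2+2] is less certain but is the one that builds ring C and its stereocentre. In step economy, the alternative needs A1 and A2 (several steps each), the cycloaddition and about four further operations. That exceeds the nine linear steps of the chosen plan, whose end game also frees the peri-hydroxyls without any ether cleavage.

Alternative 2: The cut is C1–C2 of ring A, preceded by C3–C4, so that ring A arises from a benzocyclobutenedione and an alkyne. In the forward sense the lithium acetylide of the silylated ethynylcyclobutanol A5 would add once to the dione A6 to give the alkynyl hydroxy benzocyclobutenone A7. On heating, A7 would open electrocyclically to an ortho-quinoid ketene. Its ketene carbon would bond to the distal alkyne carbon, and transfer of the hydroxyl hydrogen to C3 would complete the quinone A8.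
- In its favour: ring A arrives directly at the quinone oxidation level without an oxidant, the position of the side chain follows from connectivity, and the key step is thermal and neutral. In redox economy of the key step this plan is the better one.
- Against it here: the closure can also take a five-membered course to an alkylidene indanedione. A saturated tertiary substituent on the alkyne should favour the quinone, but its bulk sits on the carbon that must bond. A6 is not a catalogue compound and takes several steps. The C1' stereocentre is again imported, through A5, which would need an enantioselective alkynylation of the α-quaternary ketone A4. A8 still carries the two ring B methyl ethers, with the same cleavage problem as in alternative 1, and a silyl ether that would have to be exchanged for the ester on a base-sensitive quinone.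
- Comparison: structurally, the key step closes ring A with one new C–C bond, against ring C with two in the chosen plan. Mechanistically, a pericyclic opening and radical-type closure is clean but has a known branching point, whereas the chosen ionic two-stage addition has silyl transfer as its branching point. In step economy, A6 (about four steps), A5 (about three), two steps for addition and ring expansion and at least four afterwards make it clearly longer than nine.

Alternative 3: The cuts are C3–C4, C1–C2 and C1–C8a. Ring A would be assembled onto ring B from a carbene carbon (C4), a carbonyl ligand (C1) and the two alkyne carbons (C2 and C3). In the forward sense the aryl(methoxy)carbene complex A9 of zerovalent chromium would be warmed with the alkyne A5. Alkyne insertion, CO insertion and electrocyclisation would give the 4-methoxy-1-naphthol A10, with the bulky substituent next to the phenol.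
- In its favour: three skeletal bonds form in one step, which is better in bond count than the chosen key step. The regiochemistry of terminal alkynes in this benzannulation is reliable. The C1–OH/C4–OMe pattern is ideal for oxidation to the quinone with (NH4)2Ce(NO3)6. The acetal groups on ring B come off with mild acid, so the end game is much gentler than in alternatives 1 and 2 and equal in mildness to that of the chosen plan.
- Against it here: the chemistry is stoichiometric in chromium carbonyl, with toxic metal waste and CO. The ortho acetal oxygen of A9 can chelate chromium and change its reactivity. The fully substituted propargylic carbon with its silyl ether slows alkyne insertion and favours products formed without CO insertion. C1' again comes from A5, with the same unsolved asymmetric alkynylation of A4. The silyl-to-acyl exchange would have to be fitted in at the naphthol or quinone stage, where alkoxide chemistry is poorly tolerated.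
- Comparison: structurally, the alternative builds the aromatic core and the chosen plan builds ring C; only the latter addresses the stereocentre. Mechanistically, a multi-stage organometallic cascade has more exits than the two-stage ionic [2+2]. In step economy, A9 (about three steps), A5 (about three), benzannulation, oxidation, desilylation, acylation and acetal removal come to about eleven operations against nine, plus a chromium waste stream.

Key step: step 3

Remarks on the chemistry (assumptions and one correction):
- The two naphthazarin tautomers of 18 (side chain on the quinoid or on the benzenoid ring) interconvert rapidly and are one substance. 18 is written as the tautomer of the target structure.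
- 2,5-Bis(trimethylsiloxy)furan 15 is treated as a purchased reagent.
- Correction: the two ester epimers of the cycloadduct are interchangeable only if they differ at C4' alone. A cis isomer formed kinetically on the same enolate face is epimeric at C1' and would become the enantiomer of 9 after decarboxylation. Only the trans isomer 6 is therefore carried forward, after chromatographic separation.
- The sense of asymmetric induction on this acyclic enol ether cannot be taken over from cyclic cases. The (R)-configured catalyst is written as the working choice; the configuration is to be checked at 10 or 18, and the mirror-image catalyst is used if the check demands it.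

## Route

Step 1
Reactants: 1 1,4-dimethoxybenzene; 2 2-methylpropanoyl chloride (isobutyryl chloride)
Product: 3 1-(2,5-dimethoxyphenyl)-2-methylpropan-1-one
Conditions: AlCl3 (1.1 equiv), CH2Cl2, 0 °C; poured into ice-cold 1 M HCl
Reagents that add atoms: none
Why: Friedel–Crafts acylation; all four free positions of 1 are equivalent and the product ring is deactivated against a second acylation. The low temperature and the near-stoichiometric AlCl3 avoid cleavage of the methoxy group ortho to the new carbonyl.

Step 2
Reactants: 3 1-(2,5-dimethoxyphenyl)-2-methylpropan-1-one
Product: 4 {[1-(2,5-dimethoxyphenyl)-2-methylprop-1-en-1-yl]oxy}tri(propan-2-yl)silane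
Conditions: KN(SiMe3)2 (1.2 equiv), THF, −78 → 0 °C; iPr3SiOSO2CF3 (1.3 equiv), −78 °C → rt
Reagents that add atoms: triisopropylsilyl trifluoromethanesulfonate, CC(C)[Si](OS(=O)(=O)C(F)(F)F)(C(C)C)C(C)C
Why: Silyl enol ether formation; deprotonation is possible only at the isopropyl methine, so one enolate forms, and its β-carbon carries two identical methyl groups (no E/Z question). The hard silyl triflate traps the hindered potassium enolate on oxygen.

Step 3
Reactants: 4 {[1-(2,5-dimethoxyphenyl)-2-methylprop-1-en-1-yl]oxy}tri(propan-2-yl)silane; 5 2,2,2-trifluoroethyl prop-2-enoate (1.5 equiv)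
Product: 6 2,2,2-trifluoroethyl (1S,2R)-2-(2,5-dimethoxyphenyl)-3,3-dimethyl-2-{[tri(propan-2-yl)silyl]oxy}cyclobutane-1-carboxylate (ester trans to the siloxy group)
Conditions: (3aR)-1-(2-methylphenyl)-3,3-diphenyltetrahydro-1H,3H-pyrrolo[1,2-c][1,3,2]oxazaborole (10 mol %), AlBr3 (8 mol %), CH2Cl2, −78 °C; Et3N quench at −78 °C; chromatography
Reagents that add atoms: none
Why: Proposed new method: the acrylate 5, bound s-trans through its carbonyl oxygen to the cationic boron of the AlBr3-activated oxazaborolidine, is attacked at its terminal carbon by the nucleophilic carbon C2' of 4 (Mukaiyama–Michael stage, bond C2'–C3'), giving an aryl- and siloxy-stabilised carbenium ion at C1' paired with a boron-bound ester enolate. The enolate carbon C4' then adds to C1' in a 4-exo-trig aldol-type closure (bond C1'–C4'), the only ring-closing mode open to this zwitterion, since the quaternary C2' leaves the cation no proton to lose. The closest known reaction type is the oxazaborolidine–AlBr3-catalysed [2+2] cycloaddition of cyclic trisubstituted silyl enol ethers with 2,2,2-trifluoroethyl acrylate, together with the achiral acid-catalysed Michael–aldol [2+2] of tetrasubstituted silyl enol ethers; an acyclic tetrasubstituted aryl enol ether has not been shown in the asymmetric version. Because C2' (CMe2) and C3' (CH2) are not stereogenic, the Michael stage sets no stereocentre; the C4' centre is set by the catalyst, whose diphenyl-substituted face leaves only one face of the bound enolate open to the tethered cation. The C1' centre is set in the same closure by the orientation of the carbenium ion, which is expected to place the bulky triisopropylsiloxy group trans to the ester. The step needs closure to outrun silyl transfer to the enolate oxygen, which the bulk of the silyl group and the low temperature should secure, and it needs the enol ether and not the dimethoxyarene to act as the nucleophile, which its far higher π-nucleophilicity should secure. The cold amine quench keeps the donor–acceptor cyclobutane from reopening, and separation of the trans isomer removes any cis isomer of opposite C1' configuration.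

Step 4
Reactants: 6 2,2,2-trifluoroethyl (1S,2R)-2-(2,5-dimethoxyphenyl)-3,3-dimethyl-2-{[tri(propan-2-yl)silyl]oxy}cyclobutane-1-carboxylate
Product: 7 (1S,2R)-2-(2,5-dimethoxyphenyl)-3,3-dimethyl-2-{[tri(propan-2-yl)silyl]oxy}cyclobutane-1-carboxylic acid
Conditions: LiOH·H2O (3 equiv), THF/H2O 3:1, 0 °C → rt; 1 M HCl to pH 3–4 at 0 °C
Reagents that add atoms: lithium hydroxide, [Li+].[OH-]
Why: Saponification of an activated trifluoroethyl ester, fast at low temperature. The silyl ether keeps the C1' oxygen masked so that retro-aldol opening of ring C cannot start, and any epimerisation at C4' is irrelevant because that centre is removed in step 5.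

Step 5
Reactants: 7 (1S,2R)-2-(2,5-dimethoxyphenyl)-3,3-dimethyl-2-{[tri(propan-2-yl)silyl]oxy}cyclobutane-1-carboxylic acid
Product: 9 {[(1R)-1-(2,5-dimethoxyphenyl)-2,2-dimethylcyclobutyl]oxy}tri(propan-2-yl)silane, via Barton thiohydroxamate ester 8 (not isolated)
Conditions: 1-hydroxypyridine-2(1H)-thione, DCC, DMAP (cat.), CH2Cl2, 0 °C → rt, dark; then t-BuSH (10 equiv), hν (tungsten lamp), rt
Reagents that add atoms: none
Why: Barton reductive decarboxylation; 8 fragments under visible light to CO2 and the secondary cyclobutyl radical at C4', which abstracts hydrogen from the thiol much faster than a cyclobutyl radical undergoes β-scission. C1' is not involved and keeps its configuration.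

Step 6
Reactants: 9 {[(1R)-1-(2,5-dimethoxyphenyl)-2,2-dimethylcyclobutyl]oxy}tri(propan-2-yl)silane
Product: 10 (1R)-1-(2,5-dimethoxyphenyl)-2,2-dimethylcyclobutan-1-ol
Conditions: Bu4NF (5 equiv), THF, 60 °C; aq. NH4Cl
Reagents that add atoms: none
Why: Fluoride-induced Si–O cleavage under basic, non-ionising conditions, chosen because acid would generate the aryl-stabilised cyclobutyl cation at C1'. The C1'–O bond is not broken, so the configuration is retained.

Step 7
Reactants: 10 (1R)-1-(2,5-dimethoxyphenyl)-2,2-dimethylcyclobutan-1-ol; 11 (2Z)-2-methylbut-2-enoic acid (angelic acid, 2.2 equiv)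
Product: 13 (1R)-1-(2,5-dimethoxyphenyl)-2,2-dimethylcyclobutyl (2Z)-2-methylbut-2-enoate, via angelic anhydride 12 (not isolated)
Conditions: 11, DCC (1.1 equiv), CH2Cl2, 0 °C → rt, filtered; 10, LiN(SiMe3)2 (1.1 equiv), THF, −78 °C, then the solution of 12, −78 → 0 °C; aq. NH4Cl
Reagents that add atoms: none
Why: O-acylation of a preformed lithium alkoxide with a symmetrical anhydride, which offers no choice of carbonyl and needs no nucleophilic catalyst. Under these conditions the Z-configured acyl group is not expected to isomerise by reversible conjugate addition, and the C1'–O bond is untouched.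

Step 8
Reactants: 13 (1R)-1-(2,5-dimethoxyphenyl)-2,2-dimethylcyclobutyl (2Z)-2-methylbut-2-enoate
Product: 14 (1R)-1-(3,6-dioxocyclohexa-1,4-dien-1-yl)-2,2-dimethylcyclobutyl (2Z)-2-methylbut-2-enoate
Conditions: (NH4)2Ce(NO3)6 (2.5 equiv), MeCN/H2O 2:1, 0 °C
Reagents that add atoms: water, O
Why: Oxidative demethylation of a 1,4-dimethoxyarene by two equivalents of tetravalent cerium (arene radical cation, attack of water, loss of methanol). The electron-poor conjugated ester alkene is not oxidised, and with the C1' oxygen acylated the alkoxyl-radical ring opening typical of free 1-arylcyclobutanols is shut off.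

Step 9
Reactants: 14 (1R)-1-(3,6-dioxocyclohexa-1,4-dien-1-yl)-2,2-dimethylcyclobutyl (2Z)-2-methylbut-2-enoate; 15 2,5-bis(trimethylsiloxy)furan (1.3 equiv)
Product: 18 (1R)-1-(5,8-dihydroxy-1,4-dioxo-1,4-dihydronaphthalen-2-yl)-2,2-dimethylcyclobutyl (2Z)-2-methylbut-2-enoate, via oxa-bridged bis(trimethylsiloxy) cycloadduct 16 (not isolated), via ring-opened tetraone 17 (not isolated)
Conditions: CH2Cl2, −78 °C → rt; then 1 M HCl, THF, rt
Reagents that add atoms: none
Why: Diels–Alder addition of the electron-rich disiloxyfuran to the unsubstituted, unhindered C=C of the quinone gives the bridged bis-silyl ketal 16. Acid opens both ketals, with loss of hexamethyldisiloxane, to 17, which is already at the oxidation level of the product and enolises twice to the hydrogen-bonded naphthazarin. The symmetrical diene removes any regiochemical issue and C1' is a spectator.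

## Compound list

1 | 1,4-dimethoxybenzene | COc1ccc(OC)cc1 | starting material
2 | 2-methylpropanoyl chloride (isobutyryl chloride) | CC(C)C(=O)Cl | starting material
3 | 1-(2,5-dimethoxyphenyl)-2-methylpropan-1-one | CC(C)C(=O)c1cc(OC)ccc1OC | intermediate
4 | {[1-(2,5-dimethoxyphenyl)-2-methylprop-1-en-1-yl]oxy}tri(propan-2-yl)silane | CC(C)=C(O[Si](C(C)C)(C(C)C)C(C)C)c1cc(OC)ccc1OC | intermediate
5 | 2,2,2-trifluoroethyl prop-2-enoate | C=CC(=O)OCC(F)(F)F | starting material
6 | 2,2,2-trifluoroethyl (1S,2R)-2-(2,5-dimethoxyphenyl)-3,3-dimethyl-2-{[tri(propan-2-yl)silyl]oxy}cyclobutane-1-carboxylate | CC(C)[Si](C(C)C)(C(C)C)O[C@]1(c2cc(OC)ccc2OC)[C@@H](C(=O)OCC(F)(F)F)CC1(C)C | intermediate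
7 | (1S,2R)-2-(2,5-dimethoxyphenyl)-3,3-dimethyl-2-{[tri(propan-2-yl)silyl]oxy}cyclobutane-1-carboxylic acid | CC(C)[Si](C(C)C)(C(C)C)O[C@]1(c2cc(OC)ccc2OC)[C@@H](C(=O)O)CC1(C)C | intermediate
8 | 2-thioxopyridin-1(2H)-yl (1S,2R)-2-(2,5-dimethoxyphenyl)-3,3-dimethyl-2-{[tri(propan-2-yl)silyl]oxy}cyclobutane-1-carboxylate (Barton ester, formed and consumed in step 5) | CC(C)[Si](C(C)C)(C(C)C)O[C@]1(c2cc(OC)ccc2OC)[C@@H](C(=O)ON2C=CC=CC2=S)CC1(C)C | intermediate
9 | {[(1R)-1-(2,5-dimethoxyphenyl)-2,2-dimethylcyclobutyl]oxy}tri(propan-2-yl)silane | CC(C)[Si](C(C)C)(C(C)C)O[C@]1(c2cc(OC)ccc2OC)CCC1(C)C | intermediate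
10 | (1R)-1-(2,5-dimethoxyphenyl)-2,2-dimethylcyclobutan-1-ol | O[C@]1(c2cc(OC)ccc2OC)CCC1(C)C | intermediate
11 | (2Z)-2-methylbut-2-enoic acid (angelic acid) | C/C=C(/C)C(=O)O | starting material
12 | (2Z)-2-methylbut-2-enoic anhydride (angelic anhydride, formed and consumed in step 7) | C/C=C(/C)C(=O)OC(=O)/C(C)=C\C | intermediate
13 | (1R)-1-(2,5-dimethoxyphenyl)-2,2-dimethylcyclobutyl (2Z)-2-methylbut-2-enoate | C/C=C(/C)C(=O)O[C@]1(c2cc(OC)ccc2OC)CCC1(C)C | intermediate
14 | (1R)-1-(3,6-dioxocyclohexa-1,4-dien-1-yl)-2,2-dimethylcyclobutyl (2Z)-2-methylbut-2-enoate | C/C=C(/C)C(=O)O[C@]1(C2=CC(=O)C=CC2=O)CCC1(C)C | intermediate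
15 | 2,5-bis(trimethylsiloxy)furan | C[Si](C)(C)Oc1ccc(O[Si](C)(C)C)o1 | starting material
16 | (1R)-1-[5,8-dioxo-1,4-bis(trimethylsiloxy)-1,4,4a,5,8,8a-hexahydro-1,4-epoxynaphthalen-6-yl]-2,2-dimethylcyclobutyl (2Z)-2-methylbut-2-enoate (mixture of ring-fusion diastereomers, formed and consumed in step 9) | C/C=C(/C)C(=O)O[C@]1(C2=CC(=O)C3C(C2=O)C4(O[Si](C)(C)C)C=CC3(O[Si](C)(C)C)O4)CCC1(C)C | intermediate
17 | (1R)-2,2-dimethyl-1-(1,4,5,8-tetraoxo-1,4,4a,5,8,8a-hexahydronaphthalen-2-yl)cyclobutyl (2Z)-2-methylbut-2-enoate (formed and consumed in step 9) | C/C=C(/C)C(=O)O[C@]1(C2=CC(=O)C3C(C2=O)C(=O)C=CC3=O)CCC1(C)C | intermediate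
18 | (1R)-1-(5,8-dihydroxy-1,4-dioxo-1,4-dihydronaphthalen-2-yl)-2,2-dimethylcyclobutyl (2Z)-2-methylbut-2-enoate | C/C=C(/C)C(=O)O[C@]1(C2=CC(=O)c3c(O)ccc(O)c3C2=O)CCC1(C)C | target

## Step count and least certain steps

Total: 9 steps. Longest linear sequence: 9 steps (1 → 18); 2, 5, 11 and 15 enter directly.

**Step 3 (key step, Proposed new method).** Three processes are most likely to go wrong:
- silyl transfer within the zwitterion, leading to open-chain Michael addition instead of ring closure, because closure must join a hindered tertiary cation to an enolate carbon next to a quaternary centre;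
- insufficient facial discrimination in the closure, or reversible reopening of the donor–acceptor cyclobutane under the Lewis acid, either of which lowers the enantiomeric purity at C1';
- deactivation of the catalyst by binding to the methoxy groups.

Fallback, using known chemistry: setting out from 4 and 5, the same partners would be combined under an achiral acid catalyst ((CF3SO2)2NH or EtAlCl2, CH2Cl2, −78 °C), the established racemic Michael–aldol [2+2], to give the racemic trans cycloadduct F1. Saponification as in step 4 would give the racemic trans acid F2. This would be resolved by crystallisation with 1-phenylethylamine (whichever enantiomer gives the less soluble salt of the wanted acid) as the 1-phenylethylammonium salt F3. Acidification would return the route at 7. The carboxyl group thus serves both as the traceless activator and as the resolution handle.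

**Step 7.** The likely failures are geometric isomerisation of the Z-acyl group to the E-isomer, through reversible conjugate addition or γ-deprotonation during a slow acylation, and incomplete acylation of the shielded tertiary alkoxide. Fallback: setting out from 10, the alcohol would be acylated with 2-[bis(2,2,2-trifluoroethoxy)phosphoryl]propanoic acid (DCC, through the phosphonoketene, or the acid chloride on the lithium alkoxide). No alkene is present, so forcing conditions are harmless. This gives the phosphonopropanoate ester F4. A Still–Gennari olefination (KN(SiMe3)2, 18-crown-6, THF, −78 °C, acetaldehyde) would then build the Z-alkene on the ester and return the route at 13.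

**Step 9.** The likely failures are conjugate (Mukaiyama–Michael) addition of the siloxyfuran to the quinone in place of cycloaddition, and loss of the tertiary acyloxy group by elimination from a hydroquinone-type tautomer during the acid-induced collapse. Fallback: setting out from 14, a Diels–Alder reaction with the known diene (1E,3E)-1,4-bis(trimethylsiloxy)buta-1,3-diene F5 (toluene, 60–80 °C) would give the cis-fused bis(siloxy) tetrahydronaphthoquinone adduct F6. Oxidation of its two allylic silyl ethers with CrO3/H2SO4 in acetone at 0 °C (hexavalent chromium; the established oxidation of siloxydiene–quinone adducts to peri-hydroxyquinones) would return the route at 17, which tautomerises to 18.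

**Step 6.** The likely failure is incomplete Si–O cleavage, because the silicon is shielded by three isopropyl groups and a tertiary, neopentyl-type alkoxy group; prolonged heating with fluoride then risks base-induced degradation. Fallback: setting out from 3, the series would be repeated with the smaller silyl group:
- KN(SiMe3)2 and t-BuMe2SiOSO2CF3 would give the tert-butyldimethylsilyl enol ether F7.
- The [2+2] reaction with 5 as in step 3 would give the tert-butyldimethylsilyl cycloadduct F8.
- Saponification would give the acid F9.
- Decarboxylation through the Barton ester F10 would give the tert-butyldimethylsilyl ether F11.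
- Bu4NF at room temperature would cleave F11 and return the route at 10.

The price is a higher risk of silyl transfer in the ring-forming step.

## Further compounds

F1 | step 3 | 2,2,2-trifluoroethyl trans-2-(2,5-dimethoxyphenyl)-3,3-dimethyl-2-{[tri(propan-2-yl)silyl]oxy}cyclobutane-1-carboxylate, racemate (1S*,2R*) | CC(C)[Si](C(C)C)(C(C)C)OC1(c2cc(OC)ccc2OC)C(C(=O)OCC(F)(F)F)CC1(C)C
F2 | step 3 | trans-2-(2,5-dimethoxyphenyl)-3,3-dimethyl-2-{[tri(propan-2-yl)silyl]oxy}cyclobutane-1-carboxylic acid, racemate (1S*,2R*) | CC(C)[Si](C(C)C)(C(C)C)OC1(c2cc(OC)ccc2OC)C(C(=O)O)CC1(C)C
F3 | step 3 | 1-phenylethan-1-aminium (1S,2R)-2-(2,5-dimethoxyphenyl)-3,3-dimethyl-2-{[tri(propan-2-yl)silyl]oxy}cyclobutane-1-carboxylate (the structure does not show the hand of the amine) | CC([NH3+])c1ccccc1.CC(C)[Si](C(C)C)(C(C)C)O[C@]1(c2cc(OC)ccc2OC)[C@@H](C(=O)[O-])CC1(C)C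
F4 | step 7 | (1R)-1-(2,5-dimethoxyphenyl)-2,2-dimethylcyclobutyl 2-[bis(2,2,2-trifluoroethoxy)phosphoryl]propanoate (both epimers at the phosphonate-bearing carbon) | CC(C(=O)O[C@]1(c2cc(OC)ccc2OC)CCC1(C)C)P(=O)(OCC(F)(F)F)OCC(F)(F)F
F5 | step 9 | (1E,3E)-1,4-bis(trimethylsiloxy)buta-1,3-diene | C[Si](C)(C)O/C=C/C=C/O[Si](C)(C)C
F6 | step 9 | (1R)-1-[1,4-dioxo-5,8-bis(trimethylsiloxy)-1,4,4a,5,8,8a-hexahydronaphthalen-2-yl]-2,2-dimethylcyclobutyl (2Z)-2-methylbut-2-enoate (cis-fused, mixture of diastereomers) | C/C=C(/C)C(=O)O[C@]1(C2=CC(=O)C3C(C2=O)C(O[Si](C)(C)C)C=CC3O[Si](C)(C)C)CCC1(C)C
F7 | step 6 | tert-butyl{[1-(2,5-dimethoxyphenyl)-2-methylprop-1-en-1-yl]oxy}dimethylsilane | CC(C)=C(O[Si](C)(C)C(C)(C)C)c1cc(OC)ccc1OC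
F8 | step 6 | 2,2,2-trifluoroethyl (1S,2R)-2-{[tert-butyl(dimethyl)silyl]oxy}-2-(2,5-dimethoxyphenyl)-3,3-dimethylcyclobutane-1-carboxylate | CC(C)(C)[Si](C)(C)O[C@]1(c2cc(OC)ccc2OC)[C@@H](C(=O)OCC(F)(F)F)CC1(C)C
F9 | step 6 | (1S,2R)-2-{[tert-butyl(dimethyl)silyl]oxy}-2-(2,5-dimethoxyphenyl)-3,3-dimethylcyclobutane-1-carboxylic acid | CC(C)(C)[Si](C)(C)O[C@]1(c2cc(OC)ccc2OC)[C@@H](C(=O)O)CC1(C)C
F10 | step 6 | 2-thioxopyridin-1(2H)-yl (1S,2R)-2-{[tert-butyl(dimethyl)silyl]oxy}-2-(2,5-dimethoxyphenyl)-3,3-dimethylcyclobutane-1-carboxylate | CC(C)(C)[Si](C)(C)O[C@]1(c2cc(OC)ccc2OC)[C@@H](C(=O)ON2C=CC=CC2=S)CC1(C)C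
F11 | step 6 | tert-butyl{[(1R)-1-(2,5-dimethoxyphenyl)-2,2-dimethylcyclobutyl]oxy}dimethylsilane | CC(C)(C)[Si](C)(C)O[C@]1(c2cc(OC)ccc2OC)CCC1(C)C
A1 | alternative 1 | 3,6-dimethoxy-2-(trimethylsilyl)phenyl trifluoromethanesulfonate | COc1ccc(OC)c([Si](C)(C)C)c1OS(=O)(=O)C(F)(F)F
A2 | alternative 1 | (1R)-1-(furan-3-yl)-2,2-dimethylcyclobutyl (2Z)-2-methylbut-2-enoate | C/C=C(/C)C(=O)O[C@]1(c2ccoc2)CCC1(C)C
A3 | alternative 1 | (1R)-1-(5,8-dimethoxy-1,4-dihydro-1,4-epoxynaphthalen-2-yl)-2,2-dimethylcyclobutyl (2Z)-2-methylbut-2-enoate (both bridgehead epimers) | C/C=C(/C)C(=O)O[C@]1(C2=CC3OC2c2c(OC)ccc(OC)c23)CCC1(C)C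
A4 | alternative 1 | 2,2-dimethylcyclobutan-1-one | CC1(C)CCC1=O
A5 | alternative 2 | triethyl{[(1R)-1-ethynyl-2,2-dimethylcyclobutyl]oxy}silane | CC[Si](CC)(CC)O[C@]1(C#C)CCC1(C)C
A6 | alternative 2 | 2,5-dimethoxybicyclo[4.2.0]octa-1,3,5-triene-7,8-dione (3,6-dimethoxybenzocyclobutenedione) | COc1ccc(OC)c2c1C(=O)C2=O
A7 | alternative 2 | 8-{[(1R)-2,2-dimethyl-1-(triethylsiloxy)cyclobutyl]ethynyl}-8-hydroxy-2,5-dimethoxybicyclo[4.2.0]octa-1,3,5-trien-7-one (both carbinol epimers) | CC[Si](CC)(CC)O[C@]1(C#CC2(O)C(=O)c3c(OC)ccc(OC)c32)CCC1(C)C
A8 | alternative 2 | 2-[(1R)-2,2-dimethyl-1-(triethylsiloxy)cyclobutyl]-5,8-dimethoxynaphthalene-1,4-dione | CC[Si](CC)(CC)O[C@]1(C2=CC(=O)c3c(OC)ccc(OC)c3C2=O)CCC1(C)C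
A9 | alternative 3 | pentacarbonyl{[2,5-bis(methoxymethoxy)phenyl](methoxy)methylidene}chromium (zerovalent chromium) | COC(c1cc(OCOC)ccc1OCOC)=[Cr](=C=O)(=C=O)(=C=O)(=C=O)=C=O
A10 | alternative 3 | 2-[(1R)-2,2-dimethyl-1-(triethylsiloxy)cyclobutyl]-4-methoxy-5,8-bis(methoxymethoxy)naphthalen-1-ol | CC[Si](CC)(CC)O[C@]1(c2cc(OC)c3c(OCOC)ccc(OCOC)c3c2O)CCC1(C)C
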